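The plan rests on cutting the ε ring (C1'–C6', carotenoid numbering) at C1'–C6' and C2'–C3'. Its only alkene, C4'=C5', lies β,γ to the lone stereocentre C6', so the ring is a Diels–Alder adduct. One catalyst-controlled cycloaddition of methacrolein to an (E)-silyloxymethyl-substituted 2-methylbutadiene builds the ring, both bonds, the alkene position and C6' in one operation. The formyl group then becomes the second C1' methyl and C7' a tetrazolyl sulfone, which is joined to a C20 dialdehyde; a Sharpless-derived epoxy aldehyde completes the C40 chain, and acid contracts the 5,6-epoxide to the 5,8-furanoid ring.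

Key step: step 3

Remarks on the chemistry (assumptions):
- Locants are carotenoid locants; primed locants belong to the ε half. The target is (5R,8R,6'R)-5,8-epoxy-5,8-dihydro-β,ε-carotene.
- The sense of induction in step 3 is taken from the formyl C–H···O binding model, under which the (S)-prolinol-derived oxazaborolidinium gives (S)-configured formyl-bearing carbons with methacrolein. The (R)-prolinol-derived catalyst is therefore specified, and the sign of rotation of the known alcohol 8 is the check.
- Crocetin dialdehyde 11 is taken as a purchasable carotenoid building block.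

Step 1
Reactants: 1 (2E)-3-methylpent-2-en-4-yn-1-ol
Product: 2 tert-butyldimethyl{[(2E)-3-methylpent-2-en-4-yn-1-yl]oxy}silane
Conditions: TBSCl, imidazole, CH2Cl2, 0 °C to rt
Reagents that add atoms: tert-butyldimethylsilyl chloride, CC(C)(C)[Si](C)(C)Cl
Why: Imidazole-promoted silylation of a primary allylic alcohol; the silyl ether keeps the oxygen weakly Lewis basic towards the cationic boron catalyst of step 3 and is lost without an extra step in step 4.

Step 2
Reactants: 2 tert-butyldimethyl{[(2E)-3-methylpent-2-en-4-yn-1-yl]oxy}silane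
Product: 3 tert-butyldimethyl{[(2E)-3-methylpenta-2,4-dien-1-yl]oxy}silane
Conditions: H2 (1 atm), Pd/CaCO3 poisoned with Pb(OAc)2, quinoline, hexane, rt, stopped after one equivalent of H2
Reagents that add atoms: none
Why: Lindlar semihydrogenation takes the terminal alkyne to a vinyl group and stops there; the (E)-trisubstituted alkene is untouched, so C7' sits outside in the s-cis diene.

Step 3
Reactants: 3 tert-butyldimethyl{[(2E)-3-methylpenta-2,4-dien-1-yl]oxy}silane; 4 methacrolein
Product: 5 (1R,2S)-2-({[tert-butyl(dimethyl)silyl]oxy}methyl)-1,3-dimethylcyclohex-3-ene-1-carbaldehyde (cis; ring C1 = C1', ring C2 = C6')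
Conditions: (R)-1-(2-methylphenyl)-3,3-diphenyltetrahydro-1H,3H-pyrrolo[1,2-c][1,3,2]oxazaborole (C24H24BNO, from (R)-α,α-diphenylprolinol and o-tolylboronic acid; 20 mol %), HN(SO2CF3)2 (17 mol %), 4 (2 equiv), CH2Cl2, −78 °C, then −40 °C
Reagents that add atoms: none
Why: The triflimide-activated oxazaborolidine binds methacrolein through boron and a formyl C–H···O contact, lowers its LUMO and holds it s-trans over one catalyst phenyl group, so that the diene adds in a concerted, asynchronous [4+2] cycloaddition whose early bond joins the two unsubstituted CH2 termini (C2' of the enal, C3' of the diene). The closest known reaction type is the oxazaborolidinium-catalysed Diels–Alder reaction of 2-substituted acroleins with acyclic 1,3-dienes. The ε ring is closed by this intermolecular cycloaddition, suprafacial on both partners and through an endo transition state, which forms C2'–C3' and C1'–C6' and leaves the alkene only at C4'=C5'. C1' is set by the catalyst, because the (R)-configured cation shields the α-re face of the bound enal and C6' bonds to the α-si face (CHO, =CH2, CH3 counterclockwise as seen by the diene); C6' is set relative to C1' by the endo position of the formyl group towards the (E)-diene, which puts CHO cis to the CH2OSi group. The step needs C1'-to-C6' ("ortho") regiochemistry against the weaker opposing pull of the C5' methyl, secured by the large LUMO coefficient at the enal β-carbon meeting the unhindered terminus C3' remote from the bulky silyloxymethyl group; it also needs endo over exo approach, secured by the (E) geometry with C7' outside and the usual endo preference of the formyl group with acyclic dienes. Since C1' later becomes achiral, only the configuration at C6' is carried forward.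

Step 4
Reactants: 5 (1R,2S)-2-({[tert-butyl(dimethyl)silyl]oxy}methyl)-1,3-dimethylcyclohex-3-ene-1-carbaldehyde
Product: 8 [(1R)-2,6,6-trimethylcyclohex-2-en-1-yl]methanol ((R)-α-cyclogeraniol), via hydrazone 6 (not isolated), via silyl ether 7 (not isolated)
Conditions: N2H4·H2O, KOH, diethylene glycol, 130 °C then 200 °C; work-up with 1 M HCl in THF, rt
Reagents that add atoms: none
Why: Wolff–Kishner reduction (Huang-Minlon procedure) of a non-enolisable aldehyde via its hydrazone turns CHO into CH3, which makes C1' an achiral gem-dimethyl carbon while C6' (no acidifying group) keeps its configuration, and the hot base with the acidic work-up removes the primary silyl ether.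

Step 5
Reactants: 8 [(1R)-2,6,6-trimethylcyclohex-2-en-1-yl]methanol
Product: 9 1-phenyl-5-({[(1R)-2,6,6-trimethylcyclohex-2-en-1-yl]methyl}sulfanyl)-1H-tetrazole
Conditions: 1-phenyl-1H-tetrazole-5-thiol, PPh3, DIAD, THF, 0 °C to rt
Reagents that add atoms: 1-phenyl-1H-tetrazole-5-thiol, Sc1nnnn1-c1ccccc1
Why: Mitsunobu thioetherification of a primary alcohol with the acidic tetrazole thiol; substitution occurs at C7', so the neighbouring stereocentre C6' is not involved.

Step 6
Reactants: 9 1-phenyl-5-({[(1R)-2,6,6-trimethylcyclohex-2-en-1-yl]methyl}sulfanyl)-1H-tetrazole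
Product: 10 1-phenyl-5-({[(1R)-2,6,6-trimethylcyclohex-2-en-1-yl]methyl}sulfonyl)-1H-tetrazole
Conditions: (NH4)6Mo7O24·4H2O (10 mol %), 30% aq. H2O2, EtOH, 0 °C to rt
Reagents that add atoms: hydrogen peroxide, OO
Why: Molybdate-catalysed peroxide oxidation takes the sulfide to the sulfone and is selective for sulfur over the trisubstituted ring alkene.

Step 7
Reactants: 10 1-phenyl-5-({[(1R)-2,6,6-trimethylcyclohex-2-en-1-yl]methyl}sulfonyl)-1H-tetrazole; 11 crocetin dialdehyde ((2E,4E,6E,8E,10E,12E,14E)-2,6,11,15-tetramethylhexadeca-2,4,6,8,10,12,14-heptaenedial)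
Product: 13 (2E,4E,6E,8E,10E,12E,14E,16E)-2,6,11,15-tetramethyl-17-[(1R)-2,6,6-trimethylcyclohex-2-en-1-yl]heptadeca-2,4,6,8,10,12,14,16-octaenal (C30 aldehyde with CHO at C8), via potassium sulfonyl carbanion 12 (not isolated)
Conditions: KN(SiMe3)2 (1.05 equiv), THF, −78 °C; then added to 11 (3 equiv) in THF, −78 °C to rt, dark; aq. NH4Cl
Reagents that add atoms: none
Why: Julia–Kocienski olefination: the potassium sulfonyl carbanion adds to one formyl group of the excess dialdehyde, and Smiles rearrangement with loss of SO2 and the tetrazololate should give the (E)-C7'=C8' alkene; C6' carries no acidic hydrogen and is not affected.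

Step 8
Reactants: 13 C30 aldehyde
Product: 14 (2E,4E,6E,8E,10E,12E,14E,16E)-2,6,11,15-tetramethyl-17-[(1R)-2,6,6-trimethylcyclohex-2-en-1-yl]heptadeca-2,4,6,8,10,12,14,16-octaen-1-ol
Conditions: NaBH4, MeOH/THF, 0 °C, dark
Reagents that add atoms: none
Why: Borohydride 1,2-reduction of the conjugated aldehyde to the allylic alcohol; the polyene is left intact.

Step 9
Reactants: 14 C30 alcohol
Product: 15 [(2E,4E,6E,8E,10E,12E,14E,16E)-2,6,11,15-tetramethyl-17-[(1R)-2,6,6-trimethylcyclohex-2-en-1-yl]heptadeca-2,4,6,8,10,12,14,16-octaen-1-yl]triphenylphosphonium bromide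
Conditions: PPh3·HBr, MeOH/CH2Cl2, rt, dark
Reagents that add atoms: triphenylphosphine hydrobromide, Br.c1ccc(cc1)P(c1ccccc1)c1ccccc1
Why: Standard conversion of a polyene allylic alcohol into its phosphonium salt: ionisation gives a delocalised cation that triphenylphosphine captures at the terminal carbon C8, and the remote C6' centre cannot ionise.

Step 10
Reactants: 16 β-cyclocitral (2,6,6-trimethylcyclohex-1-ene-1-carbaldehyde)
Product: 17 β-cyclogeraniol ((2,6,6-trimethylcyclohex-1-en-1-yl)methanol)
Conditions: NaBH4, MeOH, 0 °C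
Reagents that add atoms: none
Why: Borohydride 1,2-reduction of a hindered enal whose β-carbon is fully substituted gives the allylic alcohol.

Step 11
Reactants: 17 β-cyclogeraniol
Product: 18 [(1R,6R)-2,2,6-trimethyl-7-oxabicyclo[4.1.0]heptan-1-yl]methanol
Conditions: Ti(OiPr)4 (20 mol %), D-(−)-diethyl tartrate (24 mol %), t-BuOOH (2 equiv), 4 Å MS, CH2Cl2, −20 °C
Reagents that add atoms: tert-butyl hydroperoxide, CC(C)(C)OO
Why: Katsuki–Sharpless epoxidation of the tetrasubstituted allylic alcohol: by the empirical face rule (L-(+)-tartrate turns geraniol into its (2S,3S)-epoxide) the D-(−)-tartrate complex delivers oxygen to the opposite face of C5=C6, which sets C5 as R and, through the cis ring fusion, C6.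

Step 12
Reactants: 18 [(1R,6R)-2,2,6-trimethyl-7-oxabicyclo[4.1.0]heptan-1-yl]methanol
Product: 19 (1S,6R)-2,2,6-trimethyl-7-oxabicyclo[4.1.0]heptane-1-carbaldehyde
Conditions: Pr4N[RuO4] (5 mol %), N-methylmorpholine N-oxide, 4 Å MS, CH2Cl2, rt
Reagents that add atoms: none
Why: Ley–Griffith oxidation of a primary alcohol under neutral conditions; the aldehyde has no α-hydrogen and the epoxide is not touched (the descriptor at the former C6 changes only through ligand priority).

Step 13
Reactants: 15 C30 phosphonium bromide; 19 (1S,6R)-2,2,6-trimethyl-7-oxabicyclo[4.1.0]heptane-1-carbaldehyde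
Product: 21 (5R,6S,6'R)-5,6-epoxy-5,6-dihydro-β,ε-carotene, via phosphorus ylide 20 (not isolated)
Conditions: NaOMe, MeOH/CH2Cl2, 0 °C to rt, dark
Reagents that add atoms: none
Why: Wittig olefination of a non-enolisable aldehyde with a polyene-stabilised ylide forms C7=C8; either geometry of this alkene is acceptable because step 14 passes through a C6–C8 allyl cation, and the basic medium leaves the epoxide and C6' untouched.

Step 14
Reactants: 21 (5R,6S,6'R)-5,6-epoxy-5,6-dihydro-β,ε-carotene
Product: 22 (5R,8R,6'R)-5,8-epoxy-5,8-dihydro-β,ε-carotene (target)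
Conditions: HCl (cat., about 0.01 M) in CHCl3/Et2O, 0 °C, minutes; aq. NaHCO3; preparative HPLC
Reagents that add atoms: none
Why: Acid-catalysed 5,6-epoxide to 5,8-furanoid rearrangement, known for carotenoid epoxides including those with an ε ring at the far end: C6–O ionises to a polyene-stabilised allyl cation and the C5 oxygen (C5 untouched, R) closes the five-membered ring on C8 without a useful facial preference, so the (8R) target must be separated from its C8 epimer by HPLC, and the epimer is recycled by re-equilibration under the same conditions.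

Compound list
1 | (2E)-3-methylpent-2-en-4-yn-1-ol | C#C/C(C)=C/CO | starting material
2 | tert-butyldimethyl{[(2E)-3-methylpent-2-en-4-yn-1-yl]oxy}silane | C#C/C(C)=C/CO[Si](C)(C)C(C)(C)C | intermediate
3 | tert-butyldimethyl{[(2E)-3-methylpenta-2,4-dien-1-yl]oxy}silane | C=C/C(C)=C/CO[Si](C)(C)C(C)(C)C | intermediate
4 | methacrolein (2-methylprop-2-enal) | CC(=C)C=O | starting material
5 | (1R,2S)-2-({[tert-butyl(dimethyl)silyl]oxy}methyl)-1,3-dimethylcyclohex-3-ene-1-carbaldehyde | CC1=CCC[C@@](C)(C=O)[C@H]1CO[Si](C)(C)C(C)(C)C | intermediate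
6 | hydrazone of 5 | CC1=CCC[C@@](C)(/C=N/N)[C@H]1CO[Si](C)(C)C(C)(C)C | intermediate
7 | tert-butyldimethyl{[(1R)-2,6,6-trimethylcyclohex-2-en-1-yl]methoxy}silane | CC1=CCCC(C)(C)[C@H]1CO[Si](C)(C)C(C)(C)C | intermediate
8 | [(1R)-2,6,6-trimethylcyclohex-2-en-1-yl]methanol ((R)-α-cyclogeraniol) | CC1=CCCC(C)(C)[C@H]1CO | intermediate
9 | 1-phenyl-5-({[(1R)-2,6,6-trimethylcyclohex-2-en-1-yl]methyl}sulfanyl)-1H-tetrazole | CC1=CCCC(C)(C)[C@H]1CSc1nnnn1-c1ccccc1 | intermediate
10 | 1-phenyl-5-({[(1R)-2,6,6-trimethylcyclohex-2-en-1-yl]methyl}sulfonyl)-1H-tetrazole | CC1=CCCC(C)(C)[C@H]1CS(=O)(=O)c1nnnn1-c1ccccc1 | intermediate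
11 | crocetin dialdehyde, (2E,4E,6E,8E,10E,12E,14E)-2,6,11,15-tetramethylhexadeca-2,4,6,8,10,12,14-heptaenedial | O=C/C(C)=C/C=C/C(C)=C/C=C/C=C(C)/C=C/C=C(C)/C=O | starting material
12 | potassium salt of sulfone 10 metalated at C7' | CC1=CCCC(C)(C)[C@H]1[CH-]S(=O)(=O)c1nnnn1-c1ccccc1.[K+] | intermediate
13 | (2E,4E,6E,8E,10E,12E,14E,16E)-2,6,11,15-tetramethyl-17-[(1R)-2,6,6-trimethylcyclohex-2-en-1-yl]heptadeca-2,4,6,8,10,12,14,16-octaenal | CC1=CCCC(C)(C)[C@H]1/C=C/C(C)=C/C=C/C(C)=C/C=C/C=C(C)/C=C/C=C(C)/C=O | intermediate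
14 | (2E,4E,6E,8E,10E,12E,14E,16E)-2,6,11,15-tetramethyl-17-[(1R)-2,6,6-trimethylcyclohex-2-en-1-yl]heptadeca-2,4,6,8,10,12,14,16-octaen-1-ol | CC1=CCCC(C)(C)[C@H]1/C=C/C(C)=C/C=C/C(C)=C/C=C/C=C(C)/C=C/C=C(C)/CO | intermediate
15 | triphenylphosphonium bromide of 14 (phosphorus on C8) | CC1=CCCC(C)(C)[C@H]1/C=C/C(C)=C/C=C/C(C)=C/C=C/C=C(C)/C=C/C=C(C)/C[P+](c1ccccc1)(c1ccccc1)c1ccccc1.[Br-] | intermediate
16 | β-cyclocitral (2,6,6-trimethylcyclohex-1-ene-1-carbaldehyde) | CC1=C(C=O)C(C)(C)CCC1 | starting material
17 | β-cyclogeraniol ((2,6,6-trimethylcyclohex-1-en-1-yl)methanol) | CC1=C(CO)C(C)(C)CCC1 | intermediate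
18 | [(1R,6R)-2,2,6-trimethyl-7-oxabicyclo[4.1.0]heptan-1-yl]methanol | OC[C@@]12O[C@]1(C)CCCC2(C)C | intermediate
19 | (1S,6R)-2,2,6-trimethyl-7-oxabicyclo[4.1.0]heptane-1-carbaldehyde | O=C[C@@]12O[C@]1(C)CCCC2(C)C | intermediate
20 | phosphorus ylide from 15 | CC1=CCCC(C)(C)[C@H]1/C=C/C(C)=C/C=C/C(C)=C/C=C/C=C(C)/C=C/C=C(C)/C=P(c1ccccc1)(c1ccccc1)c1ccccc1 | intermediate
21 | (5R,6S,6'R)-5,6-epoxy-5,6-dihydro-β,ε-carotene (drawn 7E) | CC1=CCCC(C)(C)[C@H]1/C=C/C(C)=C/C=C/C(C)=C/C=C/C=C(C)/C=C/C=C(C)/C=C/[C@@]12O[C@]1(C)CCCC2(C)C | intermediate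
22 | (5R,8R,6'R)-5,8-epoxy-5,8-dihydro-β,ε-carotene | CC1=CCCC(C)(C)[C@H]1/C=C/C(C)=C/C=C/C(C)=C/C=C/C=C(C)/C=C/C=C(\C)[C@H]1C=C2C(C)(C)CCC[C@@]2(C)O1 | target

Total step count: 14. Longest linear sequence: 11 steps (steps 1–9, 13 and 14).

Steps most likely to fail

Step 3. The chiral Lewis acid may discriminate the two enal faces poorly with this 1,2-disubstituted, oxygenated diene, or be slowed by binding of the ether oxygen to the cationic boron centre, so that the adduct is formed in low enantiomeric purity. The fallback gives up asymmetric catalysis for resolution; it does not cure a wrong regiochemical outcome. It sets out from diene 3 and methacrolein 4: an achiral Lewis acid (Me2AlCl, CH2Cl2, −78 °C) should give the racemic adduct F1, where the endo/exo ratio no longer matters because C1' becomes achiral. F1 is taken through the conditions of step 4 to racemic α-cyclogeraniol F2. The enantiomers of F2 are separated by preparative chromatography on a cellulose-carbamate chiral stationary phase, and the (R)-enantiomer re-enters the route as compound 8.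

Step 14. Ring closure on C8 has no useful facial bias, so about half of the fully assembled, enantio-enriched material is expected as the 8-epimer, and two very similar C40 epimers must be separated. The fallback moves the ring contraction ahead of the union with the ε half. It sets out from dialdehyde 11, which is converted statistically (HC(OMe)3, MeOH, cat. pyridinium p-toluenesulfonate) into the mono(dimethyl acetal) F6. Reduction (NaBH4, MeOH) gives the hydroxy acetal F7, and PPh3·HBr in MeOH gives the acetal phosphonium bromide F8. Wittig reaction of F8 with epoxy aldehyde 19 (NaOMe, CH2Cl2/MeOH) should give the epoxy acetal F9. Dilute aqueous HCl in THF then hydrolyses the acetal and contracts the epoxide; the (8R)-furanoid C30 aldehyde F10 is separated from its stereoisomer at C8 on silica, and that isomer is re-equilibrated with acid. Finally the potassium salt 12 of sulfone 10 is added to F10 under the conditions of step 7, which forms C7'=C8' and returns to the route at target 22 without further acid.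

Step 7. The addition–rearrangement–elimination sequence may give poor E/Z control at C7'=C8' with a conjugated aldehyde, and the carbanion may attack both formyl groups. The fallback replaces the sulfone by an unstabilised ylide and corrects the geometry afterwards. It sets out from alcohol 8, which is converted (I2, PPh3, imidazole, CH2Cl2) into the iodide F3 and then (PPh3, MeCN, reflux) into the phosphonium iodide F4. Its ylide (NaN(SiMe3)2, THF, −78 °C) is added to excess dialdehyde 11 and should give mainly the (7'Z)-aldehyde F5. Iodine-catalysed isomerisation (cat. I2, hexane, daylight) converts F5 into the all-E aldehyde 13, where the route is rejoined.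

Further compounds
F1 | step 3 | racemic 2-({[tert-butyl(dimethyl)silyl]oxy}methyl)-1,3-dimethylcyclohex-3-ene-1-carbaldehyde (cis/trans mixture) | CC1=CCCC(C)(C=O)C1CO[Si](C)(C)C(C)(C)C
F2 | step 3 | racemic (2,6,6-trimethylcyclohex-2-en-1-yl)methanol | CC1=CCCC(C)(C)C1CO
F3 | step 7 | (6R)-6-(iodomethyl)-1,5,5-trimethylcyclohex-1-ene | CC1=CCCC(C)(C)[C@H]1CI
F4 | step 7 | triphenyl{[(1R)-2,6,6-trimethylcyclohex-2-en-1-yl]methyl}phosphonium iodide | CC1=CCCC(C)(C)[C@H]1C[P+](c1ccccc1)(c1ccccc1)c1ccccc1.[I-]
F5 | step 7 | (2E,4E,6E,8E,10E,12E,14E,16Z)-2,6,11,15-tetramethyl-17-[(1R)-2,6,6-trimethylcyclohex-2-en-1-yl]heptadeca-2,4,6,8,10,12,14,16-octaenal | CC1=CCCC(C)(C)[C@H]1/C=C\C(C)=C\C=C\C(C)=C\C=C\C=C(C)\C=C\C=C(C)\C=O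
F6 | step 14 | (2E,4E,6E,8E,10E,12E,14E)-16,16-dimethoxy-2,6,11,15-tetramethylhexadeca-2,4,6,8,10,12,14-heptaenal | O=C/C(C)=C/C=C/C(C)=C/C=C/C=C(C)/C=C/C=C(C)/C(OC)OC
F7 | step 14 | (2E,4E,6E,8E,10E,12E,14E)-16,16-dimethoxy-2,6,11,15-tetramethylhexadeca-2,4,6,8,10,12,14-heptaen-1-ol | OC/C(C)=C/C=C/C(C)=C/C=C/C=C(C)/C=C/C=C(C)/C(OC)OC
F8 | step 14 | [(2E,4E,6E,8E,10E,12E,14E)-16,16-dimethoxy-2,6,11,15-tetramethylhexadeca-2,4,6,8,10,12,14-heptaen-1-yl]triphenylphosphonium bromide | COC(OC)/C(C)=C/C=C/C(C)=C/C=C/C=C(C)/C=C/C=C(C)/C[P+](c1ccccc1)(c1ccccc1)c1ccccc1.[Br-]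
F9 | step 14 | (5R,6S)-5,6-epoxy-5,6-dihydro-8'-apo-β-caroten-8'-al dimethyl acetal | COC(OC)/C(C)=C/C=C/C(C)=C/C=C/C=C(C)/C=C/C=C(C)/C=C/[C@@]12O[C@]1(C)CCCC2(C)C
F10 | step 14 | (5R,8R)-5,8-epoxy-5,8-dihydro-8'-apo-β-caroten-8'-al | O=C/C(C)=C/C=C/C(C)=C/C=C/C=C(C)/C=C/C=C(\C)[C@H]1C=C2C(C)(C)CCC[C@@]2(C)O1
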